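Rings: A, methoxylated ring; B, meta-linked ring; C, second phenolic ring; D, para-linked ring. The 18-membered ring is opened at the C(sp3)–C(sp2) bond between the bridge CH2 remote from ring B and C1 of ring C (para to its hydroxyl). The key step exploits this ArCH2CH2–Ar unit as the anti-Markovnikov hydroarylation retron of a ring B vinyl group: 9-BBN hydroboration and intramolecular B-alkyl Suzuki–Miyaura coupling with the ring C bromide close the macrocycle in one operation. The precursor is an acyclic tetraaryl bis-benzyl ether bearing that vinyl group and bromide; its ring D–ring A bridge arises from the same reaction run intermolecularly, both diaryl ethers from Chan–Lam couplings.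

Key step: step 7

Remark: the target has no stereocentre; compounds 1, 2, 7 and 10 are taken as catalogue compounds.

Step 1
Reactants: 1 3-hydroxy-2-iodo-4-methoxybenzaldehyde; 2 (3-vinylphenyl)boronic acid
Product: 3 2-iodo-4-methoxy-3-(3-vinylphenoxy)benzaldehyde
Conditions: Cu(OAc)2 (1.5 equiv), pyridine, 4 Å MS, CH2Cl2, air, rt
Reagents that add atoms: none
Why: Chan–Lam oxidative O-arylation (phenoxide and boron-derived aryl group meet on copper, C–O reductive elimination from trivalent copper) runs at room temperature, accepts 2,6-disubstituted and ortho-halogenated phenols, and should leave the aldehyde, the aryl iodide and the styrene untouched.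

Step 2
Reactants: 3 2-iodo-4-methoxy-3-(3-vinylphenoxy)benzaldehyde
Product: 5 2-iodo-4-methoxy-3-(3-vinylphenoxy)phenol, via aryl formate 4 (not isolated)
Conditions: 30% aq. H2O2, H2SO4 (cat.), MeOH, rt
Reagents that add atoms: hydrogen peroxide, OO
Why: Acid-catalysed Dakin oxidation, in which the para-methoxy group drives aryl migration in the peroxyhemiacetal and the formate is methanolysed in the same flask; H2O2 in acidic methanol, unlike a peracid, should not epoxidise the styrene.

Step 3
Reactants: 5 2-iodo-4-methoxy-3-(3-vinylphenoxy)phenol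
Product: 6 1-(benzyloxy)-2-iodo-4-methoxy-3-(3-vinylphenoxy)benzene
Conditions: BnBr, K2CO3, DMF, rt
Reagents that add atoms: benzyl bromide, BrCc1ccccc1
Why: Williamson ether synthesis on the phenoxide; the benzyl group keeps the phenol from consuming 9-BBN later and is removed in the last step.

Step 4
Reactants: 7 2-(benzyloxy)-5-bromobenzaldehyde
Product: 9 2-(benzyloxy)-5-bromophenol, via aryl formate 8 (not isolated)
Conditions: mCPBA, CH2Cl2, rt; then K2CO3 (cat.), MeOH, rt
Reagents that add atoms: mCPBA (3-chloroperoxybenzoic acid), O=C(OO)c1cccc(Cl)c1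
Why: Baeyer–Villiger oxidation in which the ortho-alkoxy aryl group migrates, followed by methanolysis of the formate; no alkene is present at this stage, so the peracid is safe.

Step 5
Reactants: 9 2-(benzyloxy)-5-bromophenol; 10 (4-vinylphenyl)boronic acid
Product: 11 1-(benzyloxy)-4-bromo-2-(4-vinylphenoxy)benzene
Conditions: Cu(OAc)2 (1.2 equiv), pyridine, 4 Å MS, CH2Cl2, air, rt
Reagents that add atoms: none
Why: Chan–Lam O-arylation of an unhindered phenol; the aryl bromide is inert to copper at room temperature and the styrene survives.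

Step 6
Reactants: 11 1-(benzyloxy)-4-bromo-2-(4-vinylphenoxy)benzene; 6 1-(benzyloxy)-2-iodo-4-methoxy-3-(3-vinylphenoxy)benzene
Product: 13 1-(benzyloxy)-2-{2-[4-(2-(benzyloxy)-5-bromophenoxy)phenyl]ethyl}-4-methoxy-3-(3-vinylphenoxy)benzene, via alkyl-9-BBN 12 (not isolated)
Conditions: 11, 9-BBN (1.0 equiv), THF, 0 °C to rt; then 6, Pd(dppf)Cl2 (5 mol %), AsPh3, Cs2CO3, DMF/THF/H2O, rt
Reagents that add atoms: none
Why: Intermolecular B-alkyl Suzuki–Miyaura coupling: 9-BBN places boron on the terminal carbon of the ring D styrene, the borane is fully formed before 6 is added so the ring B vinyl group never meets B–H, and zerovalent palladium should insert into the C–I bond of 6 at room temperature well before the electron-rich ring C C–Br bond.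

Step 7
Reactants: 13 1-(benzyloxy)-2-{2-[4-(2-(benzyloxy)-5-bromophenoxy)phenyl]ethyl}-4-methoxy-3-(3-vinylphenoxy)benzene
Product: 15 macrocyclic bis(benzyl ether) of the target, via alkyl-9-BBN 14 (not isolated)
Conditions: 9-BBN (2 equiv), THF, rt; H2O quench; then syringe-pump addition to Pd(dppf)Cl2 (20 mol %), AsPh3, Cs2CO3, THF/DMF/H2O, 65 °C, final concentration about 2 mM
Reagents that add atoms: none
Why: 9-BBN adds across the ring B vinyl group with boron on the terminal carbon, the base-activated alkylborate transmetalates intramolecularly to the arylpalladium bromide formed by oxidative addition of zerovalent palladium into the ring C C–Br bond, and reductive elimination from divalent palladium forms the CH2–C1(ring C) bond. The closest known reaction type is the B-alkyl Suzuki–Miyaura macrocyclization used for cyclophanes and macrolides. The one ring closed is the 18-membered macrocycle, formed by a macrocyclizing C(sp3)–C(sp2) reductive elimination from a 19-membered palladacycle and not by a Baldwin-type attack on a π bond. No stereocenter is created. The step needs terminal regioselectivity in the hydroboration, secured by the steric demand of 9-BBN, and ring closure over oligomerization, secured by slow addition at high dilution and by the two diaryl ether hinges that fold the chain. The bidentate dppf ligand should suppress β-hydride elimination, and the benzyl ethers keep the phenols from quenching the borane.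

Step 8
Reactants: 15 macrocyclic bis(benzyl ether) of the target
Product: 16 target macrocycle CNP0179896.0
Conditions: H2 (1 atm), Pd/C (10%), EtOAc/MeOH, rt
Reagents that add atoms: none
Why: Hydrogenolysis of the two benzyl aryl ethers; no halide or alkene is left, and the methyl ether, the diaryl ethers and the bibenzyl bridges are stable.

Compound list
1 | 3-hydroxy-2-iodo-4-methoxybenzaldehyde | COc1ccc(C=O)c(I)c1O | starting material
2 | (3-vinylphenyl)boronic acid | OB(O)c1cccc(C=C)c1 | starting material
3 | 2-iodo-4-methoxy-3-(3-vinylphenoxy)benzaldehyde | COc1ccc(C=O)c(I)c1Oc1cccc(C=C)c1 | intermediate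
4 | 2-iodo-4-methoxy-3-(3-vinylphenoxy)phenyl formate | COc1ccc(OC=O)c(I)c1Oc1cccc(C=C)c1 | intermediate
5 | 2-iodo-4-methoxy-3-(3-vinylphenoxy)phenol | COc1ccc(O)c(I)c1Oc1cccc(C=C)c1 | intermediate
6 | 1-(benzyloxy)-2-iodo-4-methoxy-3-(3-vinylphenoxy)benzene | COc1ccc(OCc2ccccc2)c(I)c1Oc1cccc(C=C)c1 | intermediate
7 | 2-(benzyloxy)-5-bromobenzaldehyde | O=Cc1cc(Br)ccc1OCc1ccccc1 | starting material
8 | 2-(benzyloxy)-5-bromophenyl formate | O=COc1cc(Br)ccc1OCc1ccccc1 | intermediate
9 | 2-(benzyloxy)-5-bromophenol | Oc1cc(Br)ccc1OCc1ccccc1 | intermediate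
10 | (4-vinylphenyl)boronic acid | OB(O)c1ccc(C=C)cc1 | starting material
11 | 1-(benzyloxy)-4-bromo-2-(4-vinylphenoxy)benzene | C=Cc1ccc(Oc2cc(Br)ccc2OCc2ccccc2)cc1 | intermediate
12 | 9-{2-[4-(2-(benzyloxy)-5-bromophenoxy)phenyl]ethyl}-9-borabicyclo[3.3.1]nonane | Brc1ccc(OCc2ccccc2)c(Oc2ccc(CCB3C4CCCC3CCC4)cc2)c1 | intermediate
13 | 1-(benzyloxy)-2-{2-[4-(2-(benzyloxy)-5-bromophenoxy)phenyl]ethyl}-4-methoxy-3-(3-vinylphenoxy)benzene | COc1ccc(OCc2ccccc2)c(CCc2ccc(Oc3cc(Br)ccc3OCc3ccccc3)cc2)c1Oc1cccc(C=C)c1 | intermediate
14 | 9-BBN adduct of 13 at the ring B vinyl group (boron on the terminal carbon) | COc1ccc(OCc2ccccc2)c(CCc2ccc(Oc3cc(Br)ccc3OCc3ccccc3)cc2)c1Oc1cccc(CCB2C3CCCC2CCC3)c1 | intermediate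
15 | macrocyclic bis(benzyl ether) of the target (both phenols as OBn) | COc1ccc(OCc3ccccc3)c2c1Oc1cccc(c1)CCc1ccc(OCc3ccccc3)c(c1)Oc1ccc(cc1)CC2 | intermediate
16 | CNP0179896.0, 18-membered bis(bibenzyl) macrocycle with two diaryl ether links, one OMe and two OH | COc1ccc(O)c2c1Oc1cccc(c1)CCc1ccc(O)c(c1)Oc1ccc(cc1)CC2 | target

Total step count: 8
Longest linear sequence: 6 steps (steps 1, 2, 3, 6, 7, 8)

Steps most likely to fail

Step 7. Intermolecular coupling may outrun ring closure and give oligomers, or the alkylborane may be lost by β-hydride elimination or protodeboronation while the slow ring-closing transmetalation waits. The fallback sets out from 13 and comes back at 16. An intramolecular Heck reaction of 13 (Pd(OAc)2, P(o-tol)3, K2CO3, DMF, 100 °C, high dilution) would join the same two carbons as a double bond and give the macrocyclic (E)-stilbene bis(benzyl ether) F1. Hydrogenation (H2, Pd/C) would then saturate the bridge and cleave both benzyl ethers in one operation, giving 16 directly.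

Step 6. Palladium may fail to discriminate between the hindered C–I bond of ring A and the C–Br bond of ring C, or the free vinyl group of 6 may be consumed in a Heck-type side reaction. The fallback sets out from 11 and 6 and comes back at 13; it inverts the polarity and avoids palladium. Hydroboration of 11 (9-BBN) and oxidation (NaOH, H2O2) would give 2-{4-[2-(benzyloxy)-5-bromophenoxy]phenyl}ethanol F2. An Appel reaction (CBr4, PPh3) would convert it into the primary bromide 1-(benzyloxy)-4-bromo-2-[4-(2-bromoethyl)phenoxy]benzene F3. Iodine–magnesium exchange on 6 (iPrMgCl·LiCl, THF, −20 °C) would give the arylmagnesium chloride F4. Alkylation of F4 by F3 under Li2CuCl4 catalysis (Kumada-type coupling) would give 13; the ring C bromide and the vinyl group are inert to these conditions.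

Step 2. The styrene may be oxidised or take up methanol under acid, or the electron-rich phenol may be over-oxidised to a quinone. The fallback sets out from 1 and comes back at 6; the formate rearrangement is done before any alkene is present.
- Protection of 1 (4-methoxybenzyl chloride, K2CO3, DMF) would give 2-iodo-4-methoxy-3-[(4-methoxybenzyl)oxy]benzaldehyde F5.
- mCPBA, then K2CO3/MeOH, would give, by way of the aryl formate F6, the phenol 2-iodo-4-methoxy-3-[(4-methoxybenzyl)oxy]phenol F7.
- Benzylation (BnBr, K2CO3) would give the mixed diether 1-(benzyloxy)-2-iodo-4-methoxy-3-[(4-methoxybenzyl)oxy]benzene F8.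
- DDQ (CH2Cl2/H2O) would remove the 4-methoxybenzyl group to give 3-(benzyloxy)-2-iodo-6-methoxyphenol F9.
- Chan–Lam coupling of F9 with 2 (Cu(OAc)2, pyridine, air) would give 6.

Further compounds
F1 | step 7 | macrocyclic (E)-stilbene bis(benzyl ether) | COc1ccc(OCc3ccccc3)c2c1Oc1cccc(c1)/C=C/c1ccc(OCc3ccccc3)c(c1)Oc1ccc(cc1)CC2
F2 | step 6 | 2-{4-[2-(benzyloxy)-5-bromophenoxy]phenyl}ethanol | OCCc1ccc(Oc2cc(Br)ccc2OCc2ccccc2)cc1
F3 | step 6 | 1-(benzyloxy)-4-bromo-2-[4-(2-bromoethyl)phenoxy]benzene | BrCCc1ccc(Oc2cc(Br)ccc2OCc2ccccc2)cc1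
F4 | step 6 | [6-(benzyloxy)-3-methoxy-2-(3-vinylphenoxy)phenyl]magnesium chloride | COc1ccc(OCc2ccccc2)c([Mg]Cl)c1Oc1cccc(C=C)c1
F5 | step 2 | 2-iodo-4-methoxy-3-[(4-methoxybenzyl)oxy]benzaldehyde | COc1ccc(C=O)c(I)c1OCc1ccc(OC)cc1
F6 | step 2 | 2-iodo-4-methoxy-3-[(4-methoxybenzyl)oxy]phenyl formate | COc1ccc(OC=O)c(I)c1OCc1ccc(OC)cc1
F7 | step 2 | 2-iodo-4-methoxy-3-[(4-methoxybenzyl)oxy]phenol | COc1ccc(O)c(I)c1OCc1ccc(OC)cc1
F8 | step 2 | 1-(benzyloxy)-2-iodo-4-methoxy-3-[(4-methoxybenzyl)oxy]benzene | COc1ccc(OCc2ccccc2)c(I)c1OCc1ccc(OC)cc1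
F9 | step 2 | 3-(benzyloxy)-2-iodo-6-methoxyphenol | COc1ccc(OCc2ccccc2)c(I)c1O
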